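**Assumptions (one line):** for the alternatives, the aryne source is taken as the 1,2‑dibromide A1 and the acyclic diene as the 1,1‑dimethoxy‑3‑silyloxy diene A6. Precursor 8 (C17H26O5) and product 10 (C17H24O4) of the key step differ by exactly one molecule of water, and their skeletons need no correction.

## Structural features

The target (C29H40O7) is a depside: two benzene rings joined only by an aryl ester, with the carbonyl on C1 of ring A and the oxygen on C4 of ring B. Ring A is a 2‑heptyl‑4,6‑dimethoxybenzoyl unit. Ring B is a 2‑methoxy‑6‑pentylbenzoic acid that carries the ester oxygen para to its free carboxyl group. There are no stereocentres and no double‑bond isomers, so nothing has to be controlled in that sense. The fragile groups are the aryl ester, which alkoxide or hydroxide cleaves and which can fragment through an ortho‑phenoxide, and the electron‑rich ring B acid, which must be unmasked last under neutral conditions. The real difficulty is that both carbonyl carbons are flanked by two ortho substituents, so the ring A carboxyl is a poor partner for ordinary esterification with a weakly nucleophilic phenol. In addition, three phenolic oxygens must end as methyl ethers while a fourth becomes the ester oxygen. The key step exploits the polyketide pattern of ring A: carboxyl on C1, heptyl on C2 and oxygens on C4 and C6 are what a 3,5,7‑trioxotetradecanoate chain gives when it folds by an aldol reaction that forms the C1–C2 bond. The same mask that holds the carboxyl and O‑6 together as a dioxinone later serves as the acyl donor for the hindered ester.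

## Logic of the disconnections

**18 to 17.** The bond cut is the O–CH2 bond of a benzyl ester on the ring B carboxyl. A free acid would intercept the acylating species and would be methylated, so it stays masked until the end. The demand is a neutral unmasking with nothing else reducible present, which holds for 17.

**17 to 16.** Two O–CH3 bonds are cut, at O‑6 of ring A (next to the depside carbonyl) and at O‑2 of ring B (next to the benzyl ester). In 16 both oxygens are hydrogen‑bonded to a neighbouring ester carbonyl, which is what keeps them silent during the coupling. Leaving them free until this point removes any need to tell the two hydroxyls of ring B apart with protecting groups. The demand is a methylation free of alkoxide and hydroxide so that the aryl ester survives.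

**16 to 11 and 14.** The depside C(=O)–O bond between C1 of ring A and O‑4 of ring B is cut, giving two halves of similar size. In 11 the carboxyl and O‑6 are tied in a six‑membered acetonide that releases ketene 15 on irradiation, so the hindered carbonyl is delivered as an unhindered sp carbon and no acid activation is needed. The demands are that O‑4 of ring A is already capped in 11, that 14 offers one free hydroxyl (O‑4) and one chelated hydroxyl (O‑2), and that 16 tolerates the light.

**14 to 13 to 12.** The benzyl O–CH2 bond on the carboxylate and then the ring B C1–CO2H bond are cut. Compound 12 already holds the pentyl chain and both oxygens in the right 1,3,5 pattern. The demand is carboxylation next to the pentyl group (ortho to one hydroxyl, para to the other) and not between the hydroxyls, followed by alkylation on the carboxylate only.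

**11 to 10.** The O–CH3 bond at O‑7 (O‑4 of ring A) is cut. This is the only free phenol of 10; capping it sets the 4‑methoxy group and removes a nucleophile that would compete for 15. The base must not open the acylal.

**10 to 8 (key).** The ring A bond C1–C2 (C4a–C5 of 10) is cut and the aromatic C=C bonds are written back as carbonyl groups, passing through 9. A tetrasubstituted benzene becomes a linear chain in which the position of every substituent is already fixed. The demand is that C5 of the dioxinone, and no other atom, attacks the heptyl ketone, and that water is then lost.

**8 to 4 and 6 (6 from 5).** The C3′–C4′ bond of the side chain, between the terminal methylene and the heptyl ketone carbon, is cut, passing through 7. The eight‑carbon tail then arrives as a simple acyl donor. The demands are C‑acylation at the terminal carbon of 7, and an acyl donor that carries no acidic N–H and releases a leaving group basic enough to take up the new acidic proton. For this reason 6 is filtered free of its hydrochloride by‑product before use.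

**4 to 1 and 2.** The C1′–C2′ bond between the methylene on C6 and the acetyl carbonyl is cut; both pieces are commercial. The demand is γ‑selective acylation of 3, with a second equivalent of 3 because the product is the stronger acid.

## Other disconnections considered

**Alternative 1:**
- **Cut:** two substituent bonds are removed from an intact ring A at once, the C2–heptyl bond and the C1–carboxyl bond, leaving an aryne.
- **Forward key step:** 1,2‑dibromo‑3,5‑dimethoxybenzene A1 would be treated with excess heptylmagnesium bromide A2 (C7H15MgBr). Halogen–magnesium exchange and elimination of the metal halide would release 3,5‑dimethoxybenzyne A3. A second equivalent of A2 would add to the aryne carbon meta to the adjacent methoxy group, which places the new carbon–magnesium bond next to that oxygen. Carbon dioxide A4 would then give 2‑heptyl‑4,6‑dimethoxybenzoic acid A5.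
- **In its favour:** three components are joined in one flask, both methyl ethers are present from the start, and no ring has to be built.
- **Against it here:** A5 is a di‑ortho‑substituted, unactivated acid. The depside bond would need mixed‑anhydride activation toward the free 4‑hydroxyl of 14 and then one O‑methylation to reach 17. The orientation of the addition rests on polarisation by a single methoxy group, exchange can begin at either bromine, and the alkyl halide set free by the exchange can alkylate the arylmagnesium.
- **Comparison, structure:** both plans give the same 1‑carboxy‑2‑alkyl‑4,6‑dioxygenated ring. In the chosen plan the pattern follows from the chain and cannot appear as an isomer; the aryne route depends on a directing effect.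
- **Comparison, mechanism:** strongly basic organometallic steps on a substrate without sensitive groups (acceptable) stand against an amine‑mediated aldol at room temperature.
- **Comparison, step economy:** the alternative is the better one, about two steps to A5 against five to 11 and about seven steps in all against ten, and it needs no photochemical equipment. It gives up the built‑in acyl donor.

**Alternative 2:**
- **Cut:** ring B is opened through C1–C2 and C5–C6 into a four‑carbon ketene‑acetal diene and a two‑carbon ynoate.
- **Forward key step:** 1,1‑dimethoxy‑3‑(trimethylsilyloxy)buta‑1,3‑diene A6 and benzyl oct‑2‑ynoate A7 would be heated together. The unsubstituted diene terminus should bond to the pentyl‑bearing β‑carbon and the acetal carbon to the ester‑bearing α‑carbon. Loss of one methoxy group as the alcohol, together with the silyl group, would aromatise the adduct to benzyl 4‑hydroxy‑2‑methoxy‑6‑pentylbenzoate A8.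
- **In its favour:** A8 has the 2‑methoxy and 4‑hydroxy groups of ring B already told apart and the benzyl ester in place. After union with 11 as in step 8 only the ring A hydroxyl would remain to be methylated, and acylation of A8 with an activated form of A5 would give 17 directly.
- **Against it here:** it does nothing for ring A or for the hindered ester bond, where the difficulty lies. Ynoates with a β‑alkyl group are slow dienophiles toward such dienes and need temperatures at which the moisture‑sensitive diene degrades. The orientation again rests on polarisation.
- **Comparison, structure:** A8 is a better ring B partner than 14; on this point the alternative is superior.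
- **Comparison, mechanism:** a thermal cycloaddition with elimination stands against carboxylation of an existing ring, which needs no ring construction.
- **Comparison, step economy:** about three steps to A8 (ester, diene, annulation) against two to 14, roughly equal once the simpler late methylation is counted. Because it concerns the other ring, it does not compete with the chosen key step and could be combined with it.

**Alternative 3:**
- **Cut:** ring A is opened through C1–C6 and C2–C3 into a cyclic dimethoxy diene and an ynoate that carries the heptyl chain.
- **Forward key step:** 1,3‑dimethoxycyclohexa‑1,3‑diene A9, formed by conjugation of the dissolving‑metal reduction product of the parent dimethoxyarene, would be heated with benzyl dec‑2‑ynoate A10 to give the bicyclo[2.2.2]octadiene A11. Cycloreversion with loss of ethene A12 would leave benzyl 2‑heptyl‑4,6‑dimethoxybenzoate A13, which hydrogenolysis would convert into A5.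
- **In its favour:** ring A is assembled with all its substituents, both methyl ethers included, in one neutral thermal operation from two simple pieces. The polarisation of diene and ynoate is matched, so the orientation should be reliable.
- **Against it here:** β‑alkyl ynoates and the ethene extrusion call for temperatures well above 150 °C. The diene tends to aromatise or disproportionate, so modest efficiency is to be expected. As in alternative 1, the product is an unactivated hindered acid derivative, so the depside bond still needs separate activation and ring B still needs one methylation after coupling with 14.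
- **Comparison, structure:** the same ring A pattern results, with both oxygens already methylated, which is better than the chosen plan, where ring A needs two methylation steps.
- **Comparison, mechanism:** two ring bonds formed by cycloaddition under forcing conditions stand against one ring bond formed by an aldol at room temperature; both have inherent regiocontrol.
- **Comparison, step economy:** about three steps to A5 against five to 11 and about eight in all against ten, so the alternative is shorter. The chosen plan keeps the mild conditions and the acyl‑transfer ability of the dioxinone.

Key step: step 4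

## Route

Step 1
Reactants: 1 2,2,6-trimethyl-4H-1,3-dioxin-4-one; 2 acetyl chloride
Product: 4 2,2-dimethyl-6-(2-oxopropyl)-4H-1,3-dioxin-4-one, via lithium dienolate 3 (not isolated)
Conditions: LiN(SiMe3)2 (2.0 equiv), 1 (2.0 equiv), THF, −78 °C; then 2 (1.0 equiv), −78 °C; aq. NH4Cl
Reagents that add atoms: none
Why: LiN(SiMe3)2 removes a proton from the C6 methyl group to give the extended enolate 3, which is acylated at its γ-carbon by the acid chloride (vinylogous crossed Claisen acylation). Because product 4 is more acidic than 1, a second equivalent of 3 serves as base and returns to 1 on work-up, which keeps the acylation from stalling or running on to a diacyl compound.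

Step 2
Reactants: 5 octanoyl chloride
Product: 6 1-(1H-imidazol-1-yl)octan-1-one
Conditions: imidazole (2.0 equiv), THF, 0 °C to rt; filter, concentrate
Reagents that add atoms: imidazole, c1c[nH]cn1
Why: Nucleophilic acyl substitution at the acid chloride; the second equivalent of imidazole takes up HCl and is filtered off as its hydrochloride. The N-acylimidazole is free of N–H acid, reacts only once with a carbanion and releases imidazolide, which is why it is preferred to the acid chloride for step 3.

Step 3
Reactants: 4 2,2-dimethyl-6-(2-oxopropyl)-4H-1,3-dioxin-4-one; 6 1-(1H-imidazol-1-yl)octan-1-one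
Product: 8 6-(2,4-dioxoundecyl)-2,2-dimethyl-4H-1,3-dioxin-4-one, via dilithium dianion 7 (not isolated)
Conditions: LiN(i-Pr)2 (2.1 equiv), THF, −78 °C; then 6 (1.0 equiv), −78 to −40 °C; aq. HCl (pH 3), 0 °C; used at once
Reagents that add atoms: none
Why: Two equivalents of LiN(i-Pr)2 remove first a proton from the doubly activated C1′ methylene and then one from the terminal methyl group; dianion 7 reacts at the last-formed, more basic terminal carbon, the usual regiochemistry of β-dicarbonyl dianions, in a crossed Claisen condensation with 6. The expelled imidazolide deprotonates the new 1,3-diketone, so 7 is not consumed as a base. Compound 8 is taken on promptly because such tricarbonyl chains cyclise on silica or on standing.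

Step 4
Reactants: 8 6-(2,4-dioxoundecyl)-2,2-dimethyl-4H-1,3-dioxin-4-one
Product: 10 5-heptyl-7-hydroxy-2,2-dimethyl-4H-1,3-benzodioxin-4-one, via aldol carbinol 9 (not isolated)
Conditions: Et3N (2 equiv), CH2Cl2, rt; then aq. HCl wash
Reagents that add atoms: none
Why: Et3N reversibly enolises the C2′ ketone of the side chain toward C1′, which creates a dienolate conjugated through C6=C5 of the dioxinone whose terminus C5 is also pushed by the ring oxygen O1. C5 then adds to the C4′ ketone, the carbon that carries the heptyl group, through a six-membered chair-like transition state to give carbinol 9; the closure is 6-(enolendo)-exo-trig, because the nucleophilic π system lies inside the new ring and the carbonyl oxygen ends up outside it. Hydroxide is lost from 9 by E1cB elimination across C5–C6 of the new ring and the remaining ring ketone enolises to the phenol, so aromatisation makes the sequence irreversible and leaves the new bond between the carboxyl-bearing and the heptyl-bearing carbon of ring A. The closest known reaction type is the base-mediated intramolecular aldol condensation of 1,3,5-tricarbonyl chains to resorcylates, here in its dioxinone-masked form. No stereocentre is created in the product: the carbinol centre of 9 forms without control and is erased by the dehydration. The selectivity required is for this C–C closure over lactonisation to a pyranone and over Claisen closure onto the carboxyl carbon; the dioxinone secures it by holding the C4 carbonyl trans to the side chain across C5=C6 so that no chain atom can reach it, by tying up O1 as an acetal oxygen and by lowering the electrophilicity of C4. Regioselectivity needs no control, since attack of C5 on the C2′ ketone would give a four-membered ring.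

Step 5
Reactants: 10 5-heptyl-7-hydroxy-2,2-dimethyl-4H-1,3-benzodioxin-4-one
Product: 11 5-heptyl-7-methoxy-2,2-dimethyl-4H-1,3-benzodioxin-4-one
Conditions: MeI (1.5 equiv), K2CO3 (2 equiv), acetone, rt
Reagents that add atoms: iodomethane, CI
Why: Williamson ether synthesis at the only free phenol, which is acidic because it is para to the carbonyl group. K2CO3 in acetone provides no alkoxide or hydroxide, so the acylal carbonyl of the dioxinone ring is not attacked.

Step 6
Reactants: 12 olivetol (5-pentylbenzene-1,3-diol)
Product: 13 olivetolic acid (2,4-dihydroxy-6-pentylbenzoic acid)
Conditions: MeOMgOCO2Me (2 M in DMF, 4 equiv), 120 °C; then ice-cold aq. HCl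
Reagents that add atoms: methoxymagnesium methyl carbonate (MeOMgOCO2Me), COC(=O)O[Mg]OC
Why: Kolbe–Schmitt-type ortho-carboxylation: the Mg-bound aryloxide is carboxylated by the methyl carbonate ligand and the product is held as an Mg salicylate-type chelate, which drives the equilibrium. The ring carbon ortho to one hydroxyl and para to the other is the most nucleophilic position of 12 (the two such positions are equivalent), which should give the 2,4-dihydroxy-6-pentyl pattern; cold acidification avoids decarboxylation.

Step 7
Reactants: 13 olivetolic acid (2,4-dihydroxy-6-pentylbenzoic acid)
Product: 14 benzyl 2,4-dihydroxy-6-pentylbenzoate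
Conditions: BnBr (1.05 equiv), KHCO3 (1.2 equiv), DMF, rt
Reagents that add atoms: benzyl bromide, BrCc1ccccc1
Why: SN2 alkylation of the carboxylate; KHCO3 ionises only the carboxylic acid, so neither phenol is benzylated, and room temperature avoids decarboxylation of the β-resorcylic acid.

Step 8
Reactants: 11 5-heptyl-7-methoxy-2,2-dimethyl-4H-1,3-benzodioxin-4-one; 14 benzyl 2,4-dihydroxy-6-pentylbenzoate
Product: 16 benzyl 4-[(2-heptyl-6-hydroxy-4-methoxybenzoyl)oxy]-2-hydroxy-6-pentylbenzoate, via quinone ketene 15 (not isolated)
Conditions: hν (300 nm), 14 (1.5 equiv), degassed CH2Cl2 (0.01 M), rt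
Reagents that add atoms: none
Why: Excitation of the benzodioxinone causes a retro-[4+2] fragmentation that expels acetone and leaves quinone ketene 15, whose acylating carbon is sp-hybridised and therefore not shielded by the two ortho substituents that make the parent acid hard to esterify. The free 4-hydroxyl of 14 adds to the ketene (photochemical acylation of phenols by benzodioxinones, a known route to depsides), while the 2-hydroxyl is hydrogen-bonded to the benzyl ester and flanked by it. The product is an ortho-hydroxy aryl ester, a chromophore that sheds excitation by proton transfer and should therefore resist photo-Fries rearrangement during the irradiation.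

Step 9
Reactants: 16 benzyl 4-[(2-heptyl-6-hydroxy-4-methoxybenzoyl)oxy]-2-hydroxy-6-pentylbenzoate
Product: 17 benzyl 4-[(2-heptyl-4,6-dimethoxybenzoyl)oxy]-2-methoxy-6-pentylbenzoate
Conditions: MeI (6 equiv), K2CO3 (4 equiv), DMF, rt to 40 °C
Reagents that add atoms: iodomethane, CI
Why: Double Williamson methylation of the two hydrogen-bonded phenols; K2CO3 in DMF breaks the chelates and the excess of MeI captures each phenoxide as it forms. No alkoxide, hydroxide or alcohol is present, so neither the aryl ester nor the benzyl ester should be cleaved.

Step 10
Reactants: 17 benzyl 4-[(2-heptyl-4,6-dimethoxybenzoyl)oxy]-2-methoxy-6-pentylbenzoate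
Product: 18 4-[(2-heptyl-4,6-dimethoxybenzoyl)oxy]-2-methoxy-6-pentylbenzoic acid
Conditions: H2 (1 atm), 10% Pd/C, EtOAc, rt
Reagents that add atoms: none
Why: Hydrogenolysis of the benzylic C–O bond on palladium under neutral conditions; the aryl ester, the aryl methyl ethers and the alkyl chains are inert. The hindered aryl ester is never exposed to base or acid in the unmasking.

## Compound list

1 | 2,2,6-trimethyl-4H-1,3-dioxin-4-one | CC1=CC(=O)OC(C)(C)O1 | starting material
2 | acetyl chloride | CC(=O)Cl | starting material
3 | lithium 2,2-dimethyl-6-methylidene-6H-1,3-dioxin-4-olate (lithium dienolate of 1; formed in the flask, not isolated) | [Li+].C=C1C=C([O-])OC(C)(C)O1 | intermediate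
4 | 2,2-dimethyl-6-(2-oxopropyl)-4H-1,3-dioxin-4-one | CC(=O)CC1=CC(=O)OC(C)(C)O1 | intermediate
5 | octanoyl chloride | CCCCCCCC(=O)Cl | starting material
6 | 1-(1H-imidazol-1-yl)octan-1-one | CCCCCCCC(=O)n1ccnc1 | intermediate
7 | dilithium dianion of 4 (C2′ enolate and terminal carbanion of the oxopropyl chain; formed in the flask, not isolated) | [Li+].[Li+].[CH2-]C([O-])=CC1=CC(=O)OC(C)(C)O1 | intermediate
8 | 6-(2,4-dioxoundecyl)-2,2-dimethyl-4H-1,3-dioxin-4-one | CCCCCCCC(=O)CC(=O)CC1=CC(=O)OC(C)(C)O1 | intermediate
9 | 5-heptyl-5-hydroxy-2,2-dimethyl-5,6-dihydro-4H-1,3-benzodioxine-4,7(8H)-dione (racemic aldol carbinol; formed in the flask, not isolated) | CCCCCCCC1(O)CC(=O)CC2=C1C(=O)OC(C)(C)O2 | intermediate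
10 | 5-heptyl-7-hydroxy-2,2-dimethyl-4H-1,3-benzodioxin-4-one | CCCCCCCc1cc(O)cc2OC(C)(C)OC(=O)c12 | intermediate
11 | 5-heptyl-7-methoxy-2,2-dimethyl-4H-1,3-benzodioxin-4-one | CCCCCCCc1cc(OC)cc2OC(C)(C)OC(=O)c12 | intermediate
12 | olivetol (5-pentylbenzene-1,3-diol) | CCCCCc1cc(O)cc(O)c1 | starting material
13 | olivetolic acid (2,4-dihydroxy-6-pentylbenzoic acid) | CCCCCc1cc(O)cc(O)c1C(=O)O | intermediate
14 | benzyl 2,4-dihydroxy-6-pentylbenzoate | CCCCCc1cc(O)cc(O)c1C(=O)OCc1ccccc1 | intermediate
15 | 5-heptyl-3-methoxy-6-(oxomethylidene)cyclohexa-2,4-dien-1-one (quinone ketene; formed in the flask, not isolated) | CCCCCCCC1=CC(OC)=CC(=O)C1=C=O | intermediate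
16 | benzyl 4-[(2-heptyl-6-hydroxy-4-methoxybenzoyl)oxy]-2-hydroxy-6-pentylbenzoate | CCCCCCCc1cc(OC)cc(O)c1C(=O)Oc1cc(CCCCC)c(C(=O)OCc2ccccc2)c(O)c1 | intermediate
17 | benzyl 4-[(2-heptyl-4,6-dimethoxybenzoyl)oxy]-2-methoxy-6-pentylbenzoate | CCCCCCCc1cc(OC)cc(OC)c1C(=O)Oc1cc(CCCCC)c(C(=O)OCc2ccccc2)c(OC)c1 | intermediate
18 | 4-[(2-heptyl-4,6-dimethoxybenzoyl)oxy]-2-methoxy-6-pentylbenzoic acid (no stereocentres) | CCCCCCCc1cc(OC)cc(OC)c1C(=O)Oc1cc(CCCCC)c(C(=O)O)c(OC)c1 | target

## Step count and least certain steps

Total step count: 10. Longest linear sequence: 7 steps (1, 3, 4, 5, 8, 9, 10). Step 2 and steps 6–7 are side branches.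

**Step 4 (key step).** The most likely failure is that the sequence stalls at the carbinol stage because dehydration is slow, or that the tricarbonyl chain is lost by retro-Claisen cleavage or uncontrolled cyclisation before the amine-mediated closure is complete. Fallback, from 8 to 17: the acyl end is unmasked instead of kept. Heating 8 in toluene at 110 °C with benzyl alcohol should release the acyl ketene and give benzyl 3,5,7-trioxotetradecanoate F1. The same aldol fold, under mild base followed by acid-promoted dehydration, should give benzyl 2-heptyl-4,6-dihydroxybenzoate F2. Methylation of both hydroxyls (MeI, K2CO3) would give benzyl 2-heptyl-4,6-dimethoxybenzoate F3 (the same compound as A13), and hydrogenolysis 2-heptyl-4,6-dimethoxybenzoic acid F4 (the same compound as A5). Its mixed anhydride with (CF3CO)2O in toluene should acylate the free 4-hydroxyl of 14 to give benzyl 4-[(2-heptyl-4,6-dimethoxybenzoyl)oxy]-2-hydroxy-6-pentylbenzoate F5, and one methylation (MeI, K2CO3, DMF) returns to the route at 17.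

**Step 3.** Proton transfer from the newly formed, more acidic product to unreacted dianion, O-acylation, or a second acylation could lower the conversion. Fallback, from 1 and 5 to 8: the dienolate of 1 is acylated with allyl 3-chloro-3-oxopropanoate to give prop-2-en-1-yl 4-(2,2-dimethyl-4-oxo-4H-1,3-dioxin-6-yl)-3-oxobutanoate F6. Soft enolisation with MgCl2 and pyridine and C-acylation with 5 at the methylene between ketone and ester would give prop-2-en-1-yl 2-[(2,2-dimethyl-4-oxo-4H-1,3-dioxin-6-yl)acetyl]-3-oxodecanoate F7. Deallylation with Pd(PPh3)4 and morpholine, followed by decarboxylation, comes back at 8.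

**Step 6.** Carboxylation could occur at the carbon between the two hydroxyls, or the acid could decarboxylate during work-up. Fallback, from 12 to 13: Vilsmeier–Haack formylation (POCl3, DMF), which is directed to the position next to the pentyl chain, should give 2,4-dihydroxy-6-pentylbenzaldehyde F8. Lindgren–Pinnick oxidation (NaClO2, NaH2PO4, sulfamic acid as hypochlorite scavenger) then returns to the route at 13.

**Step 8.** Competitive light absorption by 14 and by the product could slow ketene generation. The ketene could also be lost to dimerisation or to traces of water, and slow photo-Fries rearrangement of the product is possible. Fallback, from 11 to 17: the acylal is opened with NaOCH2Ph (NaH, benzyl alcohol, THF) to give benzyl 2-heptyl-6-hydroxy-4-methoxybenzoate F9. Methylation would give F3, and from there the fallback of step 4 is followed: hydrogenolysis to F4, (CF3CO)2O-mediated esterification with 14 to F5, and methylation to 17.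

**Step 9.** The ring A ortho-phenoxide could expel the ring B phenoxide (ketene-type fragmentation followed by methylation of the wrong oxygen), the acyl group could migrate, or the hindered chelated hydroxyls could be methylated incompletely. Fallback, from 14 and 11 to 17: all methyl ethers are placed before the ester bond is made. Selective allylation of the non-chelated hydroxyl of 14 (allyl bromide, K2CO3, 1 equiv, acetone) would give benzyl 2-hydroxy-6-pentyl-4-(prop-2-en-1-yloxy)benzoate F10. Methylation would give benzyl 2-methoxy-6-pentyl-4-(prop-2-en-1-yloxy)benzoate F11, and Pd(PPh3)4 with morpholine would give benzyl 4-hydroxy-2-methoxy-6-pentylbenzoate F12 (the same compound as A8). Acid F4, reached from 11 through F9 and F3 as described for step 8, would then be esterified with F12 by the (CF3CO)2O method to give 17 directly, with no methylation after the depside bond exists.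

## Further compounds

F1 | step 4 | benzyl 3,5,7-trioxotetradecanoate | CCCCCCCC(=O)CC(=O)CC(=O)CC(=O)OCc1ccccc1
F2 | step 4 | benzyl 2-heptyl-4,6-dihydroxybenzoate | CCCCCCCc1cc(O)cc(O)c1C(=O)OCc1ccccc1
F3 | step 4 | benzyl 2-heptyl-4,6-dimethoxybenzoate | CCCCCCCc1cc(OC)cc(OC)c1C(=O)OCc1ccccc1
F4 | step 4 | 2-heptyl-4,6-dimethoxybenzoic acid | CCCCCCCc1cc(OC)cc(OC)c1C(=O)O
F5 | step 4 | benzyl 4-[(2-heptyl-4,6-dimethoxybenzoyl)oxy]-2-hydroxy-6-pentylbenzoate | CCCCCCCc1cc(OC)cc(OC)c1C(=O)Oc1cc(CCCCC)c(C(=O)OCc2ccccc2)c(O)c1
F6 | step 3 | prop-2-en-1-yl 4-(2,2-dimethyl-4-oxo-4H-1,3-dioxin-6-yl)-3-oxobutanoate | C=CCOC(=O)CC(=O)CC1=CC(=O)OC(C)(C)O1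
F7 | step 3 | prop-2-en-1-yl 2-[(2,2-dimethyl-4-oxo-4H-1,3-dioxin-6-yl)acetyl]-3-oxodecanoate (racemic) | C=CCOC(=O)C(C(=O)CCCCCCC)C(=O)CC1=CC(=O)OC(C)(C)O1
F8 | step 6 | 2,4-dihydroxy-6-pentylbenzaldehyde | CCCCCc1cc(O)cc(O)c1C=O
F9 | step 8 | benzyl 2-heptyl-6-hydroxy-4-methoxybenzoate | CCCCCCCc1cc(OC)cc(O)c1C(=O)OCc1ccccc1
F10 | step 9 | benzyl 2-hydroxy-6-pentyl-4-(prop-2-en-1-yloxy)benzoate | CCCCCc1cc(OCC=C)cc(O)c1C(=O)OCc1ccccc1
F11 | step 9 | benzyl 2-methoxy-6-pentyl-4-(prop-2-en-1-yloxy)benzoate | CCCCCc1cc(OCC=C)cc(OC)c1C(=O)OCc1ccccc1
F12 | step 9 | benzyl 4-hydroxy-2-methoxy-6-pentylbenzoate | CCCCCc1cc(O)cc(OC)c1C(=O)OCc1ccccc1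
A1 | alternative 1 | 1,2-dibromo-3,5-dimethoxybenzene | COc1cc(Br)c(Br)c(OC)c1
A2 | alternative 1 | heptylmagnesium bromide | CCCCCCC[Mg]Br
A3 | alternative 1 | 3,5-dimethoxybenzyne (1,2-didehydro-3,5-dimethoxybenzene) | COC1=CC(OC)=CC#C1
A4 | alternative 1 | carbon dioxide | O=C=O
A5 | alternative 1 | 2-heptyl-4,6-dimethoxybenzoic acid | CCCCCCCc1cc(OC)cc(OC)c1C(=O)O
A6 | alternative 2 | 1,1-dimethoxy-3-(trimethylsilyloxy)buta-1,3-diene | COC(OC)=CC(=C)O[Si](C)(C)C
A7 | alternative 2 | benzyl oct-2-ynoate | CCCCCC#CC(=O)OCc1ccccc1
A8 | alternative 2 | benzyl 4-hydroxy-2-methoxy-6-pentylbenzoate | CCCCCc1cc(O)cc(OC)c1C(=O)OCc1ccccc1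
A9 | alternative 3 | 1,3-dimethoxycyclohexa-1,3-diene | COC1=CC(OC)=CCC1
A10 | alternative 3 | benzyl dec-2-ynoate | CCCCCCCC#CC(=O)OCc1ccccc1
A11 | alternative 3 | benzyl 3-heptyl-1,5-dimethoxybicyclo[2.2.2]octa-2,5-diene-2-carboxylate (racemic) | COC1=CC2(OC)CCC1C(CCCCCCC)=C2C(=O)OCc1ccccc1
A12 | alternative 3 | ethene | C=C
A13 | alternative 3 | benzyl 2-heptyl-4,6-dimethoxybenzoate | CCCCCCCc1cc(OC)cc(OC)c1C(=O)OCc1ccccc1
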